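**Retrosynthetic overview**
1. The target is cut back, in one flask, to a 2,6-dimethoxyphenyl α-hydroxy-β,γ-unsaturated ester plus 3-phenylpropioloyl chloride. The disconnections are the lactone C5–O bond (cationic 1,3-transposition/lactonisation), C4–C4a (Friedel–Crafts acylation) and O1–C2 (demethylative 6-endo oxa-Michael closure).
2. The hydroxy ester comes from an aryl glyoxylate and an isobutenyl Grignard reagent.
3. The aryl glyoxylate comes from 1,3-dimethoxybenzene (lithiation between the two methoxy groups) and dimethyl oxalate; the arene stays symmetric until the last step.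
4. Ring order: both benzene rings are bought; the butenolide closes first and the pyranone (ring C) second, both in the final operation.

Assumption: the target SMILES has no stereocentre and no stereogenic double bond, so the compound is achiral and no enantiocontrol is needed; the one stereocentre that appears in an intermediate is racemic and is destroyed in the last step.

**Route**

Step 1
Reactants: 1 1,3-dimethoxybenzene; 2 dimethyl oxalate
Product: 4 methyl 2-(2,6-dimethoxyphenyl)-2-oxoacetate, via 2,6-dimethoxyphenyllithium 3 (not isolated)
Conditions: n-BuLi (1.05 equiv), THF, 0 °C → rt, 2 h; then cannulated into 2 (2.5 equiv), THF, −78 °C; aq. NH4Cl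
Reagents that add atoms: none
Why: The two methoxy groups direct lithiation to their shared ortho position (directed ortho-metalation), and inverse addition of the hindered aryllithium to excess dimethyl oxalate at −78 °C stops at the keto ester (nucleophilic acyl substitution) because the tetrahedral adduct survives until the quench; no stereocentre is formed.

Step 2
Reactants: 4 methyl 2-(2,6-dimethoxyphenyl)-2-oxoacetate; 5 2-methylprop-1-en-1-ylmagnesium bromide
Product: 6 methyl 2-(2,6-dimethoxyphenyl)-2-hydroxy-4-methylpent-3-enoate (racemic)
Conditions: 5 (1.2 equiv, 0.5 M in THF), THF, −78 → −20 °C; aq. NH4Cl; chromatography on Et3N-buffered silica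
Reagents that add atoms: none
Why: Chemoselective Grignard 1,2-addition to the non-enolisable ketone of the α-keto ester, which is far more electrophilic than the ester at low temperature; the new carbinol stereocentre is formed racemic because it becomes sp2 in step 4.

Step 3
Reactants: 7 3-phenylprop-2-ynoic acid
Product: 8 3-phenylprop-2-ynoyl chloride
Conditions: (COCl)2 (1.3 equiv), DMF (cat.), CH2Cl2, 0 °C → rt, 2 h; evaporate, use crude
Reagents that add atoms: oxalyl chloride, ClC(=O)C(=O)Cl
Why: Vilsmeier-type activation of the acid by DMF/oxalyl chloride gives the acid chloride at room temperature without adding HCl across the alkyne; no stereocentre is involved.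

Step 4
Reactants: 6 methyl 2-(2,6-dimethoxyphenyl)-2-hydroxy-4-methylpent-3-enoate (racemic); 8 3-phenylprop-2-ynoyl chloride
Product: 12 8-(5,5-dimethyl-2-oxo-2,5-dihydrofuran-3-yl)-7-methoxy-2-phenyl-4H-chromen-4-one, via aryl butenolide 9 (not isolated), via dimethoxy ynone 10 (not isolated), via hydroxy ynone 11 (not isolated)
Conditions: AlCl3 (1.2 equiv), CH2Cl2 (0.03 M), −20 → 0 °C, 30 min; then 8 (1.3 equiv), AlCl3 (3 equiv), 0 → 40 °C, 6 h; 1 M HCl, rt, 1 h
Reagents that add atoms: none
Why: Proposed new method: AlCl3 ionises the tertiary allylic carbinol of 6 to an allyl cation whose tertiary terminus is trapped by the ester carbonyl oxygen, and the resulting 2-methoxyfuranylium ion (the thermodynamic sink among the cations) is demethylated by chloride to butenolide 9; the acylium ion from 8 then attacks the only activated arene position (para to one methoxy, ortho to the other) to give 10, AlCl3 cleaves the methoxy group chelated to the new ketone to give 11, and the freed phenol closes 6-endo onto the ynone during the acidic quench to give the flavone; the closest known reaction types are the acid-mediated transposition–lactonisation of 2-hydroxy-3-enoates to butenolides and the AlCl3-mediated Friedel–Crafts flavone synthesis from phenol ethers and arylpropioloyl chlorides; no stereocentre is formed and the one in 6 is erased.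

**Compound list**
1 | 1,3-dimethoxybenzene | COc1cccc(OC)c1 | starting material
2 | dimethyl oxalate | COC(=O)C(=O)OC | starting material
3 | 2,6-dimethoxyphenyllithium | [Li]c1c(OC)cccc1OC | intermediate
4 | methyl 2-(2,6-dimethoxyphenyl)-2-oxoacetate | COC(=O)C(=O)c1c(OC)cccc1OC | intermediate
5 | 2-methylprop-1-en-1-ylmagnesium bromide | CC(C)=C[Mg]Br | starting material
6 | methyl 2-(2,6-dimethoxyphenyl)-2-hydroxy-4-methylpent-3-enoate (racemic) | COC(=O)C(O)(C=C(C)C)c1c(OC)cccc1OC | intermediate
7 | 3-phenylprop-2-ynoic acid (phenylpropiolic acid) | OC(=O)C#Cc1ccccc1 | starting material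
8 | 3-phenylprop-2-ynoyl chloride | ClC(=O)C#Cc1ccccc1 | intermediate
9 | 3-(2,6-dimethoxyphenyl)-5,5-dimethylfuran-2(5H)-one | COc1cccc(OC)c1C1=CC(C)(C)OC1=O | intermediate
10 | 3-[2,6-dimethoxy-3-(3-phenylprop-2-ynoyl)phenyl]-5,5-dimethylfuran-2(5H)-one | COc1ccc(C(=O)C#Cc2ccccc2)c(OC)c1C1=CC(C)(C)OC1=O | intermediate
11 | 3-[2-hydroxy-6-methoxy-3-(3-phenylprop-2-ynoyl)phenyl]-5,5-dimethylfuran-2(5H)-one | COc1ccc(C(=O)C#Cc2ccccc2)c(O)c1C1=CC(C)(C)OC1=O | intermediate
12 | 8-(5,5-dimethyl-2-oxo-2,5-dihydrofuran-3-yl)-7-methoxy-2-phenyl-4H-chromen-4-one | COc1ccc2c(=O)cc(-c3ccccc3)oc2c1C1=CC(C)(C)OC1=O | target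

**Totals and risk**
Total step count: 4.
Longest linear sequence: 3 steps (1 → 2 → 4); step 3 is a one-step side branch that makes the acylating partner.

The three steps most likely to fail, in order of risk:

First, step 4. The cascade asks one Lewis acid to do four things in sequence. The main dangers are:
- capture of the allyl cation by an ortho-methoxy oxygen, giving a 2H-chromene by-product;
- intermolecular Friedel–Crafts alkylation of the electron-rich arene by the same cation, which is the reason for the high dilution;
- incomplete ring closure of 11.

The fallback sets out from 6 and comes back at 12, building ring C by chalcone oxidation instead of acylative annulation. Compound 6 is lactonised alone with p-TsOH·H2O (10 mol %) in toluene at 80 °C and 9 is isolated. Friedel–Crafts acetylation of 9 with acetyl chloride/AlCl3 in CH2Cl2 (0 → 40 °C), with the same chelation-controlled mono-demethylation, gives 3-(3-acetyl-2-hydroxy-6-methoxyphenyl)-5,5-dimethylfuran-2(5H)-one F1. A BF3·OEt2-mediated Claisen–Schmidt condensation of F1 with benzaldehyde in dioxane at rt, acidic so that the lactone is not opened, gives the chalcone (E)-3-[2-hydroxy-6-methoxy-3-(3-phenylprop-2-enoyl)phenyl]-5,5-dimethylfuran-2(5H)-one F2. Oxidative cyclisation of F2 with I2 (cat.) in DMSO at 120 °C then gives 12.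

Second, step 2. The ketone of 4 sits between two ortho-methoxy groups, so the alkenyl Grignard reagent may add slowly or attack the ester, and 6 may ionise on silica.

The fallback sets out from 4 and comes back at 9. The more reactive 2-methylallylmagnesium chloride (allylic Grignard addition through a six-membered transition state, THF, −78 °C) gives methyl 2-(2,6-dimethoxyphenyl)-2-hydroxy-4-methylpent-4-enoate F3, a homoallylic alcohol that cannot ionise to an allyl cation. Heating F3 with p-TsOH·H2O in toluene at 90 °C protonates the 1,1-disubstituted alkene, and the tertiary cation is lactonised by the ester to 3-(2,6-dimethoxyphenyl)-3-hydroxy-5,5-dimethyldihydrofuran-2(3H)-one F4. Dehydration of F4 with SOCl2/pyridine (0 °C → rt) gives 9, which then enters step 4 at its acylation stage (8, AlCl3 3 equiv, CH2Cl2, 0 → 40 °C).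

Third, step 1. A second aryllithium may add to the very electrophilic ketone of 4, giving over-addition.

The fallback sets out from 1 and comes back at 6, reversing the order of the two C–C bond formations at the oxalate carbon so that 4 is by-passed. Compound 2 is first mono-alkenylated by inverse addition of 5 (THF, −78 °C) to give methyl 4-methyl-2-oxopent-3-enoate F5. Compound 3, made from 1 and n-BuLi as in step 1, is then added to F5 at −78 °C; 1,2-addition of the hard aryllithium to the ketone gives 6 directly.

**Further compounds**
F1 | step 4 | 3-(3-acetyl-2-hydroxy-6-methoxyphenyl)-5,5-dimethylfuran-2(5H)-one | CC(=O)c1ccc(OC)c(C2=CC(C)(C)OC2=O)c1O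
F2 | step 4 | (E)-3-[2-hydroxy-6-methoxy-3-(3-phenylprop-2-enoyl)phenyl]-5,5-dimethylfuran-2(5H)-one | COc1ccc(C(=O)/C=C/c2ccccc2)c(O)c1C1=CC(C)(C)OC1=O
F3 | step 2 | methyl 2-(2,6-dimethoxyphenyl)-2-hydroxy-4-methylpent-4-enoate (racemic) | COC(=O)C(O)(CC(C)=C)c1c(OC)cccc1OC
F4 | step 2 | 3-(2,6-dimethoxyphenyl)-3-hydroxy-5,5-dimethyldihydrofuran-2(3H)-one (racemic) | COc1cccc(OC)c1C1(O)CC(C)(C)OC1=O
F5 | step 1 | methyl 4-methyl-2-oxopent-3-enoate | COC(=O)C(=O)C=C(C)C
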